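**Retrosynthetic overview**
1. Feature: the target is an 8–5′ neolignan (phenylcoumaran). Its only non-aromatic ring, the dihydrofuran O1–C2–C3–C3a–C7a, joins guaiacyl ring A (a dihydroferulate ester in which C3a was the free C–H ortho to the phenol oxygen O1) to a syringyl C6–C3 unit (ring B, C2, C3 and the hydroxymethyl carbon) through two bonds only, C3–C3a and O1–C2.
2. The C3 hydroxymethyl group is traced back to a C3 acyl oxazolidinone. The carbonyl that steers the stereochemistry is therefore the one reduced at the end, beside an untouched methyl ester.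
3. C3–C3a and O1–C2 are cut together, giving N-sinapoyl-4-benzyloxazolidin-2-one and methyl dihydroferulate. In the forward sense, Ag2O radical cross-coupling and quinone methide closure build the dihydrofuran ring, the only ring formed in the route (rings A and B and the auxiliary ring are bought).
4. The imide is traced back to sinapic acid and the auxiliary: acetate on, N-acylation, acetate off.

Key step: step 4

Assumption: the induction arises from the s-cis, syn-carbonyl rotamer of the imide. The coupling may run through the anti-carbonyl rotamer instead, so the auxiliary enantiomer that gives (2S,3S)-9 is chosen by trial and attached in step 2.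

Step 1
Reactants: 1 sinapic acid
Product: 2 4-O-acetylsinapic acid, (E)-3-(4-acetoxy-3,5-dimethoxyphenyl)prop-2-enoic acid
Conditions: Ac2O (3 equiv), pyridine, rt; then ice-water, aq HCl
Reagents that add atoms: acetic anhydride, CC(=O)OC(C)=O
Why: Pyridine-promoted O-acetylation (nucleophilic acyl substitution) masks the syringyl phenol so that it cannot be acylated in step 2, the aqueous quench returns any mixed carboxylic–acetic anhydride to the free acid, and the E alkene is untouched with no stereocentre formed.

Step 2
Reactants: 2 4-O-acetylsinapic acid; 3 4-benzyloxazolidin-2-one (enantiomer as required for step 4)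
Product: 5 3-[(E)-3-(4-acetoxy-3,5-dimethoxyphenyl)prop-2-enoyl]-4-benzyloxazolidin-2-one, via mixed pivalic anhydride 4 (not isolated)
Conditions: PivCl, Et3N, THF, −20 °C; then LiCl, 3, −20 °C to rt
Reagents that add atoms: pivaloyl chloride, CC(C)(C)C(=O)Cl (its acyl group is held only by 4)
Why: Mixed-anhydride N-acylation of an oxazolidinone under LiCl/Et3N: the lithium-activated auxiliary attacks the less hindered cinnamoyl carbonyl of 4 rather than the pivaloyl carbonyl, the aryl acetate is far less electrophilic than the anhydride, and the auxiliary stereocentre takes no part.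

Step 3
Reactants: 5 N-(4-O-acetylsinapoyl) imide
Product: 6 N-sinapoyl-4-benzyloxazolidin-2-one, 4-benzyl-3-[(E)-3-(4-hydroxy-3,5-dimethoxyphenyl)prop-2-enoyl]oxazolidin-2-one
Conditions: pyrrolidine (1.2 equiv), CH2Cl2, 0 °C, short contact; cold aq citric acid
Reagents that add atoms: none
Why: Chemoselective aminolysis of an aryl acetate: pyrrolidine attacks the unhindered acetyl carbonyl with its phenoxide leaving group much faster than the conjugated, hindered imide carbonyls, and aza-Michael addition is held back because the donor-substituted β-aryl group (a phenoxide once freed) deactivates the enoyl acceptor.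

Step 4
Reactants: 6 N-sinapoyl-4-benzyloxazolidin-2-one; 7 methyl 3-(4-hydroxy-3-methoxyphenyl)propanoate (methyl dihydroferulate)
Product: 9 4-benzyl-3-{[(2S,3S)-2-(4-hydroxy-3,5-dimethoxyphenyl)-7-methoxy-5-(3-methoxy-3-oxopropyl)-2,3-dihydro-1-benzofuran-3-yl]carbonyl}oxazolidin-2-one, via quinone methide 8 (not isolated)
Conditions: 7 (3 equiv), Ag2O (1.5 equiv), dry CH2Cl2, N2, dark, rt; 6 added by syringe pump over several hours; filtration, chromatography (recovery of 7, removal of the minor diastereomer)
Reagents that add atoms: none
Why: Ag2O (monovalent silver, one electron per silver atom) converts both phenols into phenoxyl radicals; the radical of 6 carries side-chain spin at C8, the carbon α to the imide carbonyl and β to ring B, and the radical of 7 carries ring spin at C5, its only unsubstituted position ortho to oxygen, so their combination makes the C3–C3a bond and tautomerisation of the ring A dienone gives quinone methide 8. The ring A phenol of 8 then adds to the exocyclic quinone methide carbon in a 5-exo-trig oxa-conjugate addition, which makes the O1–C2 bond, closes the dihydrofuran ring and restores the aromaticity of ring B. The closest known reaction type is the biomimetic 8–5′ oxidative coupling of ferulate esters and of feruloyl imides or sultams bearing chiral auxiliaries with Ag2O or peroxidase/H2O2, and mixed 8–5′ couplings of hydroxycinnamyl units with 4-alkylguaiacols are known from lignin model chemistry. C3 is controlled by the auxiliary: in the s-cis, syn-carbonyl rotamer the benzyl group covers one face of C8, so with the appropriate auxiliary enantiomer ring A bonds to the Si face and C3 becomes S. C2 is controlled by C3: the phenol closes onto the quinone methide face that places ring B trans to the bulky imide, which is also the thermodynamically preferred arrangement, so C2 becomes S. The step needs cross-coupling over homo-coupling and C–C over C–O coupling: the two methoxy groups of ring B leave 6 no ring position to couple at, the saturated side chain of 7 leaves it only its ring or its oxygen, hydrogen-atom exchange with the threefold excess of 7 while 6 is kept dilute raises the share of ring A radicals against 8–8 dimerisation, 8–O–4 products are not excluded by design and must be separated, and the minor trans diastereomer still carries the auxiliary and is removed by chromatography so that a single enantiomer series goes forward.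

Step 5
Reactants: 9 trans-dihydrobenzofuran C3 imide
Product: 11 methyl 3-[(2S,3R)-2-(4-hydroxy-3,5-dimethoxyphenyl)-3-(hydroxymethyl)-7-methoxy-2,3-dihydro-1-benzofuran-5-yl]propanoate (CNP0362206.1), via C3 aldehyde 10 (not isolated)
Conditions: NaBH4 (4 equiv), THF/H2O (4:1), 0 °C to rt; aq NH4Cl
Reagents that add atoms: none
Why: Reductive cleavage of an N-acyl oxazolidinone with NaBH4 in aqueous THF: hydride adds to the exocyclic imide carbonyl, which is far more electrophilic than the methyl ester, the auxiliary leaves, aldehyde 10 is reduced at once, and no bond at C2 or C3 is touched, so the trans array is kept and the C3 descriptor changes from S to R only through the CIP ranking.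

**Compound list**
1 | sinapic acid | COc1cc(/C=C/C(O)=O)cc(OC)c1O | starting material
2 | 4-O-acetylsinapic acid | COc1cc(/C=C/C(O)=O)cc(OC)c1OC(C)=O | intermediate
3 | 4-benzyloxazolidin-2-one (one enantiomer, drawn without its configuration here and in 5, 6, 8, 9 and F11) | O=C1NC(Cc2ccccc2)CO1 | starting material
4 | 4-O-acetylsinapic pivalic mixed anhydride | COc1cc(/C=C/C(=O)OC(=O)C(C)(C)C)cc(OC)c1OC(C)=O | intermediate (not isolated)
5 | 3-[(E)-3-(4-acetoxy-3,5-dimethoxyphenyl)prop-2-enoyl]-4-benzyloxazolidin-2-one | COc1cc(/C=C/C(=O)N2C(Cc3ccccc3)COC2=O)cc(OC)c1OC(C)=O | intermediate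
6 | N-sinapoyl-4-benzyloxazolidin-2-one | COc1cc(/C=C/C(=O)N2C(Cc3ccccc3)COC2=O)cc(OC)c1O | intermediate
7 | methyl 3-(4-hydroxy-3-methoxyphenyl)propanoate | COC(=O)CCc1ccc(O)c(OC)c1 | starting material
8 | 4-benzyl-3-{(2R)-3-(3,5-dimethoxy-4-oxocyclohexa-2,5-dien-1-ylidene)-2-[2-hydroxy-3-methoxy-5-(3-methoxy-3-oxopropyl)phenyl]propanoyl}oxazolidin-2-one (quinone methide; same spatial arrangement as C3 of 9) | COC(=O)CCc1cc(OC)c(O)c(c1)[C@H](C(=O)N1C(Cc2ccccc2)COC1=O)C=C1C=C(OC)C(=O)C(OC)=C1 | intermediate (not isolated)
9 | 4-benzyl-3-{[(2S,3S)-2-(4-hydroxy-3,5-dimethoxyphenyl)-7-methoxy-5-(3-methoxy-3-oxopropyl)-2,3-dihydro-1-benzofuran-3-yl]carbonyl}oxazolidin-2-one | COC(=O)CCc1cc(OC)c2c(c1)[C@H](C(=O)N1C(Cc3ccccc3)COC1=O)[C@@H](c1cc(OC)c(O)c(OC)c1)O2 | intermediate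
10 | methyl 3-[(2S,3S)-3-formyl-2-(4-hydroxy-3,5-dimethoxyphenyl)-7-methoxy-2,3-dihydro-1-benzofuran-5-yl]propanoate | COC(=O)CCc1cc(OC)c2c(c1)[C@H](C=O)[C@@H](c1cc(OC)c(O)c(OC)c1)O2 | intermediate (not isolated)
11 | methyl 3-[(2S,3R)-2-(4-hydroxy-3,5-dimethoxyphenyl)-3-(hydroxymethyl)-7-methoxy-2,3-dihydro-1-benzofuran-5-yl]propanoate | COC(=O)CCc1cc(OC)c2c(c1)[C@H](CO)[C@@H](c1cc(OC)c(O)c(OC)c1)O2 | target

Total step count: 5. Longest linear sequence: 5 steps (1 → 2 → 5 → 6 → 9 → 11).

**Steps most likely to fail**

1. Step 4.
- What may go wrong: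
  - 8–8 self-coupling of the sinapoyl radical and C8–O coupling to the ring A oxygen may outrun the C8–C5 encounter.
  - The electron-rich syringyl phenol of the product may be oxidised further.
  - The excess ring A phenol may be dehydrogenated at its benzylic position to a ferulate that joins the coupling.
  - Free rotation about the N–acyl bond may erode the facial bias.
- Fallback: an ionic, aldol-based assembly in which C2–C3 is made in place of C3–C3a. It sets out from 7 and comes back to the route at 8, and thus at 9, both then carrying the auxiliary used for the aldol. O-Allylation of 7 (allyl bromide, K2CO3, acetone, reflux) should give allyl aryl ether F1. An aromatic Claisen rearrangement (N,N-diethylaniline, 200 °C) then moves the allyl group to the only free ortho position, giving ortho-allylphenol F2. Benzylation (BnBr, K2CO3, DMF) gives benzyl ether F3. Lemieux–Johnson cleavage (OsO4 cat, NaIO4, 2,6-lutidine, dioxane/H2O) gives arylacetaldehyde F4, and Pinnick oxidation (NaClO2, NaH2PO4, 2-methyl-2-butene, t-BuOH/H2O) gives arylacetic acid F5. Activation as in step 2 (PivCl, Et3N) gives mixed anhydride F6, which acylates (S)-4-benzyloxazolidin-2-one F12 (LiCl, Et3N) to arylacetyl imide F7. An Evans syn-aldol reaction (Bu2BOTf, i-Pr2NEt, CH2Cl2, −78 to 0 °C) with commercial 4-benzyloxy-3,5-dimethoxybenzaldehyde sets the future C3 as S from the Z boron enolate of the (S)-auxiliary and gives syn-aldol F8. Hydrogenolysis of both benzyl ethers (H2, Pd/C, EtOAc) gives bis-phenol F9, which is taken on crude because its free ortho-phenol could lactonise onto the imide. A catalytic amount of TsOH in CH2Cl2 at 0 °C ionises the syringyl carbinol to 8, which closes to the trans ring of 9 whatever the carbinol configuration.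

2. Step 5.
- What may go wrong:
  - Hydride may attack the ring carbamate carbonyl of the hindered, α-branched imide.
  - Base may induce β-elimination of the ring A phenoxide from the imide or from the transient aldehyde.
  - The methyl ester may be reduced slowly on long exposure.
- Fallback: hydrolysis first, then an electrophilic hydride. It sets out from 9 and comes back at 11. LiOH/H2O2 (THF/H2O, 0 °C, then Na2SO3) attacks the exocyclic carbonyl selectively even in hindered imides and leaves unactivated esters, giving carboxylic acid F10 and the recovered auxiliary. BH3·THF (THF, 0 °C) then reduces the acid much faster than the methyl ester under non-basic conditions.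

3. Step 3.
- What may go wrong:
  - Aminolysis of the imide (loss of the auxiliary) or conjugate addition of the amine may compete with acetate cleavage.
- Fallback: a protecting-group-free construction of the bond between ring B and the side chain. It sets out from 3 and comes back at 6. N-Acylation of 3 with acryloyl chloride (Et3N, LiCl, THF, −20 °C to rt) gives N-acryloyl imide F11. A Heck reaction with commercial 4-bromo-2,6-dimethoxyphenol (Pd(OAc)2, P(o-tol)3, Et3N, MeCN, 80 °C) then gives 6 directly as the E alkene, so steps 1 to 3 are bypassed.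

**Further compounds**
F1 | step 4 | methyl 3-(4-allyloxy-3-methoxyphenyl)propanoate | COC(=O)CCc1ccc(OCC=C)c(OC)c1
F2 | step 4 | methyl 3-(3-allyl-4-hydroxy-5-methoxyphenyl)propanoate | COC(=O)CCc1cc(CC=C)c(O)c(OC)c1
F3 | step 4 | methyl 3-(3-allyl-4-benzyloxy-5-methoxyphenyl)propanoate | COC(=O)CCc1cc(CC=C)c(OCc2ccccc2)c(OC)c1
F4 | step 4 | methyl 3-[4-benzyloxy-3-methoxy-5-(2-oxoethyl)phenyl]propanoate | COC(=O)CCc1cc(CC=O)c(OCc2ccccc2)c(OC)c1
F5 | step 4 | 2-[2-benzyloxy-3-methoxy-5-(3-methoxy-3-oxopropyl)phenyl]acetic acid | COC(=O)CCc1cc(CC(=O)O)c(OCc2ccccc2)c(OC)c1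
F6 | step 4 | mixed pivalic anhydride of F5 | COC(=O)CCc1cc(CC(=O)OC(=O)C(C)(C)C)c(OCc2ccccc2)c(OC)c1
F7 | step 4 | (S)-4-benzyl-3-{2-[2-benzyloxy-3-methoxy-5-(3-methoxy-3-oxopropyl)phenyl]acetyl}oxazolidin-2-one | COC(=O)CCc1cc(CC(=O)N2[C@@H](Cc3ccccc3)COC2=O)c(OCc2ccccc2)c(OC)c1
F8 | step 4 | (S)-4-benzyl-3-{(2S,3S)-2-[2-benzyloxy-3-methoxy-5-(3-methoxy-3-oxopropyl)phenyl]-3-(4-benzyloxy-3,5-dimethoxyphenyl)-3-hydroxypropanoyl}oxazolidin-2-one | COC(=O)CCc1cc(OC)c(OCc2ccccc2)c(c1)[C@H](C(=O)N1[C@@H](Cc2ccccc2)COC1=O)[C@@H](c1cc(OC)c(OCc2ccccc2)c(OC)c1)O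
F9 | step 4 | (S)-4-benzyl-3-{(2S,3S)-3-hydroxy-3-(4-hydroxy-3,5-dimethoxyphenyl)-2-[2-hydroxy-3-methoxy-5-(3-methoxy-3-oxopropyl)phenyl]propanoyl}oxazolidin-2-one | COC(=O)CCc1cc(OC)c(O)c(c1)[C@H](C(=O)N1[C@@H](Cc2ccccc2)COC1=O)[C@@H](c1cc(OC)c(O)c(OC)c1)O
F10 | step 5 | (2S,3S)-2-(4-hydroxy-3,5-dimethoxyphenyl)-7-methoxy-5-(3-methoxy-3-oxopropyl)-2,3-dihydro-1-benzofuran-3-carboxylic acid | COC(=O)CCc1cc(OC)c2c(c1)[C@H](C(=O)O)[C@@H](c1cc(OC)c(O)c(OC)c1)O2
F11 | step 3 | 3-acryloyl-4-benzyloxazolidin-2-one | C=CC(=O)N1C(Cc2ccccc2)COC1=O
F12 | step 4 | (S)-4-benzyloxazolidin-2-one | O=C1N[C@@H](Cc2ccccc2)CO1
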